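**Retrosynthetic overview**
1. Target ⇒ its 3',4'-di-O-benzyl ether; the last step only unmasks the ring B catechol by hydrogenolysis.
2. Key disconnection: the O1–C2 bond of ring C (carbon–oxygen ring closure) together with the 7-O–S bond ⇒ an open-chain 1-(2,4,6-trihydroxyphenyl)-3-aryl-1,3-diketone. One reagent, SO3·pyridine, closes and dehydrates ring C and sulfates the para phenol; the symmetry of the trihydroxyphenyl ring fixes the sulfate at C7.
3. Diketone ⇒ C-aroylation of the lithium polyanion of 2',4',6'-trihydroxyacetophenone with 3,4-bis(benzyloxy)benzoyl chloride made in the flask from the acid.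
4. Ring order: rings A and B are bought; ring C is the only ring made (step 2).

Assumption: the target has no stereocentre (it is achiral), so the drawn structure is the only stereoisomer; the aryl hydrogen sulfates are drawn as free acids but handled as sodium salts, the free acid being liberated by cold H+ exchange at the end.

**Step 1**
Reactants: 1 2',4',6'-trihydroxyacetophenone (dried); 2 3,4-bis(benzyloxy)benzoic acid
Product: 5 1-[3,4-bis(benzyloxy)phenyl]-3-(2,4,6-trihydroxyphenyl)propane-1,3-dione, via acid chloride 3 (not isolated), via tetralithium polyanion 4 (not isolated)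
Conditions: (a) 2, (COCl)2 (1.3 equiv), DMF (cat.), CH2Cl2, 0 °C to rt, evaporate; (b) 1, LiN(SiMe3)2 (4.2 equiv), THF, −78 °C, 1 h; add 3 (1.05 equiv) in THF, −78 °C to rt, 4 h; cold 1 M HCl
Reagents that add atoms: none
Why: Crossed Claisen-type C-aroylation of a lithium polyanion (the Cushman flavone protocol): the enolate carbon of 4 is acylated by 3 faster than the aggregated lithium phenoxides at −78 °C, any O-aroyl ester is funnelled to the same diketone by a Baker–Venkataraman-type O→C shift, and benzyl ethers are inert to LiN(SiMe3)2.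

**Step 2**
Reactants: 5 1-[3,4-bis(benzyloxy)phenyl]-3-(2,4,6-trihydroxyphenyl)propane-1,3-dione
Product: 8 3',4'-di-O-benzylluteolin 7-sulfate, via aryl sulfate 6 (not isolated), via hemiketal sulfate 7 (not isolated)
Conditions: SO3·pyridine (1.1 equiv), pyridine, 0 °C to rt, 2 h; then SO3·pyridine (1.4 equiv), 60 °C, 6 h; aq NaHCO3; C18 reversed-phase chromatography (sodium salt, pyridine-free)
Reagents that add atoms: sulfur trioxide–pyridine complex, [O-]S(=O)(=O)[n+]1ccccc1
Why: Proposed new method: a sulfative cyclodehydration in which SO3·pyridine serves twice — it first sulfates the only unchelated and most acidic phenol (the 4-OH para to the ketone; the two ortho OH groups are equivalent, so the sulfate can only end up at C7) to give 6, and then O-sulfates the tertiary hemiketal OH of the ring-closed 2-hydroxyflavanone tautomer (O1–C2 bond formed by reversible 6-exo addition of an ortho OH to the aryl ketone) to give 7, whose sulfate leaves from a carbon stabilised by O1 and the dialkoxyphenyl ring in a pyridine-assisted E1/E1cB elimination across C2–C3 (C3–H is alpha to the C4 ketone), forming the pyranone irreversibly while the remaining 5-OH is shielded by its hydrogen bond to C4=O; the closest known reactions are the acid-catalysed cyclodehydration that ends the Baker–Venkataraman flavone synthesis, Burgess-type dehydration of alcohols through sulfur-based esters, and ordinary phenol sulfation by SO3·pyridine.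

**Step 3**
Reactants: 8 3',4'-di-O-benzylluteolin 7-sulfate
Product: 9 luteolin 7-sulfate
Conditions: H2 (1 atm), Pd/C (10 wt% Pd on carbon, 10 mol% Pd), MeOH–THF–H2O, rt, stop at 2 equiv H2 uptake; filter; Dowex 50W (H+ form), 0 °C; lyophilise
Reagents that add atoms: none
Why: Catalytic hydrogenolysis of aryl benzyl ethers over palladium on carbon cleaves the benzylic C–O bonds much faster than it touches the chromone C2=C3 bond or the aryl sulfate monoester anion at 1 atm, and brief cold H+ exchange gives the free hydrogen sulfate.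

**Compound list**
1 | 2',4',6'-trihydroxyacetophenone | CC(=O)c1c(O)cc(O)cc1O | starting material
2 | 3,4-bis(benzyloxy)benzoic acid | O=C(O)c1ccc(OCc2ccccc2)c(OCc2ccccc2)c1 | starting material
3 | 3,4-bis(benzyloxy)benzoyl chloride | O=C(Cl)c1ccc(OCc2ccccc2)c(OCc2ccccc2)c1 | intermediate (not isolated)
4 | tetralithium 2-(1-oxidoethenyl)benzene-1,3,5-triolate (polyanion of 1) | [Li+].[Li+].[Li+].[Li+].C=C([O-])c1c([O-])cc([O-])cc1[O-] | intermediate (not isolated)
5 | 1-[3,4-bis(benzyloxy)phenyl]-3-(2,4,6-trihydroxyphenyl)propane-1,3-dione (keto/enol/hemiketal tautomers) | O=C(CC(=O)c1c(O)cc(O)cc1O)c1ccc(OCc2ccccc2)c(OCc2ccccc2)c1 | intermediate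
6 | 4-{3-[3,4-bis(benzyloxy)phenyl]-3-oxopropanoyl}-3,5-dihydroxyphenyl hydrogen sulfate | O=C(CC(=O)c1c(O)cc(OS(=O)(=O)O)cc1O)c1ccc(OCc2ccccc2)c(OCc2ccccc2)c1 | intermediate (not isolated)
7 | 2-[3,4-bis(benzyloxy)phenyl]-5-hydroxy-4-oxochromane-2,7-diyl bis(hydrogen sulfate), racemic at C2, stereocentre lost on elimination | O=C1CC(OS(=O)(=O)O)(c2ccc(OCc3ccccc3)c(OCc3ccccc3)c2)Oc2cc(OS(=O)(=O)O)cc(O)c12 | intermediate (not isolated)
8 | 2-[3,4-bis(benzyloxy)phenyl]-5-hydroxy-4-oxo-4H-chromen-7-yl hydrogen sulfate (3',4'-di-O-benzylluteolin 7-sulfate) | O=c1cc(-c2ccc(OCc3ccccc3)c(OCc3ccccc3)c2)oc2cc(OS(=O)(=O)O)cc(O)c12 | intermediate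
9 | luteolin 7-sulfate, 2-(3,4-dihydroxyphenyl)-5-hydroxy-4-oxo-4H-chromen-7-yl hydrogen sulfate (achiral) | O=c1cc(-c2ccc(O)c(O)c2)oc2cc(OS(=O)(=O)O)cc(O)c12 | target

**Step count and risks**
Total steps: 3. Longest linear sequence: 3 (1 or 2 → 5 → 8 → 9).

Most at risk is step 2, the new sulfative cyclodehydration. It could stall at the 2-hydroxyflavanone 7-sulfate, or sulfate one of the ortho OH groups before ring closure. The fallback uses known chemistry and sets out from 5: acid cyclodehydration (H2SO4 cat., AcOH, 95 °C, 1 h) gives 3',4'-di-O-benzylluteolin F3. Standard sulfation of its only unchelated phenol (SO3·pyridine 1.5 equiv, pyridine, rt, then aq NaHCO3) comes back to the route at 8.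

Second is step 1. The commercial hydrate of 1 must be dried fully, the tetralithium salt is poorly soluble, and O- or bis-aroylation can compete. The fallback is the classical perester Baker–Venkataraman sequence and sets out from 1 and 3. Using 3 (3.3 equiv) in pyridine at 0 °C to rt gives 2-acetylbenzene-1,3,5-triyl tris[3,4-bis(benzyloxy)benzoate] F1. Powdered KOH in pyridine at 50 °C shifts one ortho aroyl group from O to C to give 4-{3-[3,4-bis(benzyloxy)phenyl]-3-oxopropanoyl}-5-hydroxy-1,3-phenylene bis[3,4-bis(benzyloxy)benzoate] F2. K2CO3 in MeOH at rt removes the two remaining aryl esters and comes back to the route at 5.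

Third is step 3. Possible problems are partial saturation of C2=C3, inhibition of the catalyst by residual pyridine, and loss of sulfate during H+ exchange. The fallback avoids hydrogenating a sulfated flavone and sets out from 5: HBr (33% in AcOH), 70 °C cyclodehydrates and O-debenzylates in one pot to give luteolin F4. Sulfation with dicyclohexylcarbodiimide and Bu4NHSO4 in pyridine at 4 °C is known to favour the 7-OH; after Sephadex LH-20 removal of the minor 4'-sulfate and cold H+ exchange it comes back to the route at 9.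

**Further compounds**
F1 | step 1 | 2-acetylbenzene-1,3,5-triyl tris[3,4-bis(benzyloxy)benzoate] | CC(=O)c1c(OC(=O)c2ccc(OCc3ccccc3)c(OCc3ccccc3)c2)cc(OC(=O)c2ccc(OCc3ccccc3)c(OCc3ccccc3)c2)cc1OC(=O)c1ccc(OCc2ccccc2)c(OCc2ccccc2)c1
F2 | step 1 | 4-{3-[3,4-bis(benzyloxy)phenyl]-3-oxopropanoyl}-5-hydroxy-1,3-phenylene bis[3,4-bis(benzyloxy)benzoate] | O=C(CC(=O)c1ccc(OCc2ccccc2)c(OCc2ccccc2)c1)c1c(O)cc(OC(=O)c2ccc(OCc3ccccc3)c(OCc3ccccc3)c2)cc1OC(=O)c1ccc(OCc2ccccc2)c(OCc2ccccc2)c1
F3 | step 2 | 3',4'-di-O-benzylluteolin, 2-[3,4-bis(benzyloxy)phenyl]-5,7-dihydroxy-4H-chromen-4-one | O=c1cc(-c2ccc(OCc3ccccc3)c(OCc3ccccc3)c2)oc2cc(O)cc(O)c12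
F4 | step 3 | luteolin | O=c1cc(-c2ccc(O)c(O)c2)oc2cc(O)cc(O)c12
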